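**Plan**

- Retrosynthetic cuts: first the O–Si bonds at O7 and O4' and the O–CH3 bond at O5; then C2–C3 of ring C; then C3–C1' between the ketone α-carbon and ring B; last C4–C4a and the pyran ring of the chromene.
- Enabling feature: C3 sits between the C4 carbonyl and the ring B aryl carbon, so it can be a donor/acceptor carbene. C2 is only a methyl group on the ring A oxygen O1, with C–H bonds activated by O1 and held 1,6 to C3. Ring A is 2,6-dioxygenated, so a 2,6-dimethoxyaryl ketone offers the same OCH3 on either side.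
- Forward order: the pyran ring of the chromene is made on a bromoresorcinol, the ring A methyl ketone is made separately, the two are joined by ketone α-arylation, the diazo group is installed, and ring C is closed last.
- Stereochemistry: the only stereocentre, C3 (R), is created in the ring closure under control of a chiral dirhodium tetracarboxylate. After that only acidic or neutral conditions are used, because a 3-arylchroman-4-one epimerises with base.

Key step: step 8

Remark: C3 of the target is R; it is assumed that the (S)-configured catalyst Rh2(S-PTAD)4 delivers this enantiomer, and if a trial on 13 shows the opposite sense, Rh2(R-PTAD)4 is used with no other change.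

**Route**

Step 1
Reactants: 1 3,5-dimethoxyphenol
Product: 2 (3,5-dimethoxyphenoxy)triisopropylsilane
Conditions: TIPSCl, imidazole, DMF, rt
Reagents that add atoms: chlorotriisopropylsilane, CC(C)[Si](Cl)(C(C)C)C(C)C
Why: Imidazole-promoted silylation of the only phenol; the bulky silyl ether should tolerate the organolithium, phosphate and amidine bases used later and is a poor ortho-director.

Step 2
Reactants: 2 (3,5-dimethoxyphenoxy)triisopropylsilane; 3 N-methoxy-N-methylacetamide
Product: 5 1-[2,6-dimethoxy-4-(triisopropylsilyloxy)phenyl]ethanone, via 2,6-dimethoxy-4-(triisopropylsilyloxy)phenyllithium 4 (not isolated)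
Conditions: n-BuLi, THF, 0 °C → rt; then 3, −78 → 0 °C; sat. aq. NH4Cl
Reagents that add atoms: none
Why: Directed ortho-metalation should occur at the ring carbon flanked by both methoxy groups (cooperative direction, while the bulky silyloxy group shields its own ortho positions), and the aryllithium is acylated once through the chelated tetrahedral intermediate of the Weinreb ketone synthesis.

Step 3
Reactants: 6 4-bromoresorcinol
Product: 7 2-bromo-5-(triisopropylsilyloxy)phenol
Conditions: TIPSCl (1.0 equiv), imidazole, CH2Cl2, 0 °C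
Reagents that add atoms: chlorotriisopropylsilane, CC(C)[Si](Cl)(C(C)C)C(C)C
Why: Regioselective monosilylation: the hydroxyl para to bromine is unhindered, whereas the one ortho to bromine is shielded and less nucleophilic, so the bulky silyl chloride should take the former.

Step 4
Reactants: 7 2-bromo-5-(triisopropylsilyloxy)phenol; 8 3-chloro-3-methylbut-1-yne
Product: 9 [4-bromo-3-(2-methylbut-3-yn-2-yloxy)phenoxy]triisopropylsilane
Conditions: DBU, CuCl2·2H2O (1 mol %), MeCN, 0 °C → rt
Reagents that add atoms: none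
Why: Copper-catalysed O-propargylation of a phenol with a tertiary propargylic chloride (through a copper acetylide-derived electrophile) is the standard entry to aryl 1,1-dimethylpropargyl ethers and is mild enough for the aryl silyl ether.

Step 5
Reactants: 9 [4-bromo-3-(2-methylbut-3-yn-2-yloxy)phenoxy]triisopropylsilane
Product: 11 8-bromo-2,2-dimethyl-5-(triisopropylsilyloxy)-2H-chromene, via 6-bromo-2-(3-methylbuta-1,2-dienyl)-3-(triisopropylsilyloxy)phenol 10 (not isolated)
Conditions: N,N-diethylaniline, 185 °C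
Reagents that add atoms: none
Why: Thermal aromatic propargyl Claisen rearrangement can only go to the free ortho carbon (the other bears bromine); enolisation to the allenylphenol, 1,5-hydrogen shift and oxa-6π electrocyclisation should then give the 2,2-dimethylchromene with unambiguous regiochemistry.

Step 6
Reactants: 5 1-[2,6-dimethoxy-4-(triisopropylsilyloxy)phenyl]ethanone; 11 8-bromo-2,2-dimethyl-5-(triisopropylsilyloxy)-2H-chromene
Product: 12 1-[2,6-dimethoxy-4-(triisopropylsilyloxy)phenyl]-2-[2,2-dimethyl-5-(triisopropylsilyloxy)-2H-chromen-8-yl]ethanone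
Conditions: Pd2(dba)3 (2 mol %), XPhos (8 mol %), K3PO4, toluene, 100 °C
Reagents that add atoms: none
Why: Buchwald–Hartwig-type α-arylation of a ketone enolate at zerovalent palladium; the bulky biaryl phosphine handles the ortho-oxygenated bromide, the phosphate base spares the silyl ethers, and the more acidic, hindered product stays as its enolate so that diarylation is not expected.

Step 7
Reactants: 12 1-[2,6-dimethoxy-4-(triisopropylsilyloxy)phenyl]-2-[2,2-dimethyl-5-(triisopropylsilyloxy)-2H-chromen-8-yl]ethanone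
Product: 13 2-diazo-1-[2,6-dimethoxy-4-(triisopropylsilyloxy)phenyl]-2-[2,2-dimethyl-5-(triisopropylsilyloxy)-2H-chromen-8-yl]ethanone
Conditions: p-ABSA, DBU, MeCN, 0 °C → rt
Reagents that add atoms: 4-acetamidobenzenesulfonyl azide (p-ABSA), CC(=O)Nc1ccc(cc1)S(=O)(=O)N=[N+]=[N-]
Why: Regitz diazo transfer works directly on benzyl aryl ketones because the doubly activated methylene is acidic enough for DBU, and the sulfonyl azide delivers the terminal N2 unit.

Step 8
Reactants: 13 2-diazo-1-[2,6-dimethoxy-4-(triisopropylsilyloxy)phenyl]-2-[2,2-dimethyl-5-(triisopropylsilyloxy)-2H-chromen-8-yl]ethanone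
Product: 14 (3R)-3-[2,2-dimethyl-5-(triisopropylsilyloxy)-2H-chromen-8-yl]-5-methoxy-7-(triisopropylsilyloxy)chroman-4-one
Conditions: Rh2(S-PTAD)4 (dirhodium tetrakis[(S)-(1-adamantyl)(N-phthalimido)acetate], 1 mol %), PhCF3, 4 Å MS, slow addition of 13 at high dilution, 0 °C → rt
Reagents that add atoms: none
Why: Proposed new method: loss of N2 from 13 at the dirhodium catalyst should give an electrophilic donor/acceptor carbene at C3 (donor: ring B aryl; acceptor: C4 ketone) that inserts, in a concerted hydride-transfer-like three-centre transition state, into a C–H bond of an ortho O–CH3 group made hydridic by the O1 lone pair, forming C2–C3 and C3–H together; the closest known reaction types are the dirhodium-catalysed intramolecular C–H insertion of 2-alkoxyaryl diazoketones next to the ether oxygen to give chroman-4-ones and the enantioselective insertion of aryl-substituted donor/acceptor carbenes into methyl ether C–H bonds, whereas a 1,6-insertion of an α-aryl-α-diazoketone into an aryl O–CH3 group is not established. Ring C closes as a six-membered ring by 1,6-insertion, C3 and the methyl carbon being linked through C4, C4a, C8a and O1. The only new stereocentre, C3, is the carbene carbon itself, and its configuration should be fixed by the chiral pocket of the four phthalimido-carboxylate ligands, which decides the face of the rhodium-bound carbene that receives the hydrogen (catalyst control, no substrate stereocentre). The step needs insertion to win over attack of the carbene on the methoxy oxygen (five-membered oxonium ylide), over reaction with ring B and over intermolecular cyclopropanation of the chromene C3=C4 bond. The substrate should secure this because an O-methyl ylide has no allyl or benzyl group to migrate and should revert, both ortho positions of ring A carry the same OCH3 so that either rotamer about the aryl–C4 bond is productive and no ortho aryl C–H is offered, the chromene oxygen bears a quaternary carbon, the silyl ethers have no C–H next to oxygen, and slow addition at high dilution suppresses bimolecular paths.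

Step 9
Reactants: 14 (3R)-3-[2,2-dimethyl-5-(triisopropylsilyloxy)-2H-chromen-8-yl]-5-methoxy-7-(triisopropylsilyloxy)chroman-4-one
Product: 15 (3R)-3-[2,2-dimethyl-5-(triisopropylsilyloxy)-2H-chromen-8-yl]-5-hydroxy-7-(triisopropylsilyloxy)chroman-4-one
Conditions: BCl3 (1 M in CH2Cl2), CH2Cl2, −78 → −30 °C; pH 7 buffer
Reagents that add atoms: none
Why: Chelation-controlled demethylation: BCl3 binds the C4 carbonyl and cleaves only the peri 5-methoxy group (a standard reaction of 5-methoxy flavonoids), while aryl triisopropylsilyl ethers should survive at low temperature and the base-free medium should leave C3 untouched.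

Step 10
Reactants: 15 (3R)-3-[2,2-dimethyl-5-(triisopropylsilyloxy)-2H-chromen-8-yl]-5-hydroxy-7-(triisopropylsilyloxy)chroman-4-one
Product: 16 (3R)-5,7-dihydroxy-3-(5-hydroxy-2,2-dimethyl-2H-chromen-8-yl)chroman-4-one
Conditions: HF·pyridine, THF/pyridine, 0 °C → rt
Reagents that add atoms: none
Why: Fluoride cleaves both aryl Si–O bonds under buffered, weakly acidic conditions, which avoid the base-mediated enolisation that would racemise C3 and should not touch the chromene double bond.

**Compound list**

1 | 3,5-dimethoxyphenol | COc1cc(O)cc(OC)c1 | starting material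
2 | (3,5-dimethoxyphenoxy)triisopropylsilane | COc1cc(OC)cc(O[Si](C(C)C)(C(C)C)C(C)C)c1 | intermediate
3 | N-methoxy-N-methylacetamide | CON(C)C(C)=O | starting material
4 | 2,6-dimethoxy-4-(triisopropylsilyloxy)phenyllithium | [Li]c1c(OC)cc(O[Si](C(C)C)(C(C)C)C(C)C)cc1OC | intermediate (not isolated)
5 | 1-[2,6-dimethoxy-4-(triisopropylsilyloxy)phenyl]ethanone | CC(=O)c1c(OC)cc(O[Si](C(C)C)(C(C)C)C(C)C)cc1OC | intermediate
6 | 4-bromoresorcinol (4-bromobenzene-1,3-diol) | Oc1ccc(Br)c(O)c1 | starting material
7 | 2-bromo-5-(triisopropylsilyloxy)phenol | Oc1cc(O[Si](C(C)C)(C(C)C)C(C)C)ccc1Br | intermediate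
8 | 3-chloro-3-methylbut-1-yne | CC(C)(Cl)C#C | starting material
9 | [4-bromo-3-(2-methylbut-3-yn-2-yloxy)phenoxy]triisopropylsilane | C#CC(C)(C)Oc1cc(O[Si](C(C)C)(C(C)C)C(C)C)ccc1Br | intermediate
10 | 6-bromo-2-(3-methylbuta-1,2-dienyl)-3-(triisopropylsilyloxy)phenol | CC(C)=C=Cc1c(O)c(Br)ccc1O[Si](C(C)C)(C(C)C)C(C)C | intermediate (not isolated)
11 | 8-bromo-2,2-dimethyl-5-(triisopropylsilyloxy)-2H-chromene | CC1(C)C=Cc2c(O[Si](C(C)C)(C(C)C)C(C)C)ccc(Br)c2O1 | intermediate
12 | 1-[2,6-dimethoxy-4-(triisopropylsilyloxy)phenyl]-2-[2,2-dimethyl-5-(triisopropylsilyloxy)-2H-chromen-8-yl]ethanone | COc1cc(O[Si](C(C)C)(C(C)C)C(C)C)cc(OC)c1C(=O)Cc1ccc(O[Si](C(C)C)(C(C)C)C(C)C)c2C=CC(C)(C)Oc12 | intermediate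
13 | 2-diazo-1-[2,6-dimethoxy-4-(triisopropylsilyloxy)phenyl]-2-[2,2-dimethyl-5-(triisopropylsilyloxy)-2H-chromen-8-yl]ethanone | COc1cc(O[Si](C(C)C)(C(C)C)C(C)C)cc(OC)c1C(=O)C(=[N+]=[N-])c1ccc(O[Si](C(C)C)(C(C)C)C(C)C)c2C=CC(C)(C)Oc12 | intermediate
14 | (3R)-3-[2,2-dimethyl-5-(triisopropylsilyloxy)-2H-chromen-8-yl]-5-methoxy-7-(triisopropylsilyloxy)chroman-4-one | CC1(C)C=Cc2c(O[Si](C(C)C)(C(C)C)C(C)C)ccc([C@@H]3COc4cc(O[Si](C(C)C)(C(C)C)C(C)C)cc(OC)c4C3=O)c2O1 | intermediate
15 | (3R)-3-[2,2-dimethyl-5-(triisopropylsilyloxy)-2H-chromen-8-yl]-5-hydroxy-7-(triisopropylsilyloxy)chroman-4-one | CC1(C)C=Cc2c(O[Si](C(C)C)(C(C)C)C(C)C)ccc([C@@H]3COc4cc(O[Si](C(C)C)(C(C)C)C(C)C)cc(O)c4C3=O)c2O1 | intermediate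
16 | (3R)-5,7-dihydroxy-3-(5-hydroxy-2,2-dimethyl-2H-chromen-8-yl)chroman-4-one | CC1(C)C=Cc2c(O)ccc([C@@H]3COc4cc(O)cc(O)c4C3=O)c2O1 | target

**Summary**

Total step count: 10. Longest linear sequence: 8 steps (6 → 7 → 9 → 11 → 12 → 13 → 14 → 15 → 16, steps 3–10).

**Steps most likely to fail**

1. Step 8 (proposed method). The carbene may be diverted before it inserts: attack on the methoxy oxygen followed by a Stevens-type shift or demethylation, dimerisation, or intermolecular cyclopropanation. The primary C–H bond may also react too slowly, or facial control at C3 may be poor. The fallback uses known chemistry, sets out from 12 and returns at 14. Compound 12 is mono-demethylated with BCl3 (CH2Cl2, −78 °C; carbonyl chelation, the two ortho methoxy groups being equivalent) to 2-[2,2-dimethyl-5-(triisopropylsilyloxy)-2H-chromen-8-yl]-1-[2-hydroxy-6-methoxy-4-(triisopropylsilyloxy)phenyl]ethanone F1. Heating F1 with paraformaldehyde and Et2NH in MeOH (α-methylenation, then oxa-Michael closure) should give racemic 3-[2,2-dimethyl-5-(triisopropylsilyloxy)-2H-chromen-8-yl]-5-methoxy-7-(triisopropylsilyloxy)chroman-4-one F2. Noyori asymmetric transfer hydrogenation with dynamic kinetic resolution (RuCl(p-cymene)[(R,R)-TsDPEN] or its antipode, HCO2H/Et3N, EtOAc, 40 °C; C3 epimerises in the ketone, one enantiomer is reduced) should give (3R,4R)-cis-3-[2,2-dimethyl-5-(triisopropylsilyloxy)-2H-chromen-8-yl]-5-methoxy-7-(triisopropylsilyloxy)chroman-4-ol F3. Dess–Martin periodinane (CH2Cl2, 0 °C, base-free) then returns the ketone 14 without touching C3.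

2. Step 9. The Lewis acid and the HCl formed may add to or oligomerise the electron-rich chromene double bond, and a boron enolate may erode the configuration at C3. The fallback moves the demethylation to a stage with neither chromene nor stereocentre; it sets out from 5 (and uses 11) and returns at 16. Compound 5 is mono-demethylated with BCl3 to 1-[2-hydroxy-6-methoxy-4-(triisopropylsilyloxy)phenyl]ethanone F4. Silylation with TIPSOTf/2,6-lutidine gives 1-[2-methoxy-4,6-bis(triisopropylsilyloxy)phenyl]ethanone F5. α-Arylation with 11 under the conditions of step 6 gives 2-[2,2-dimethyl-5-(triisopropylsilyloxy)-2H-chromen-8-yl]-1-[2-methoxy-4,6-bis(triisopropylsilyloxy)phenyl]ethanone F6. Diazo transfer as in step 7 gives 2-diazo-2-[2,2-dimethyl-5-(triisopropylsilyloxy)-2H-chromen-8-yl]-1-[2-methoxy-4,6-bis(triisopropylsilyloxy)phenyl]ethanone F7. Insertion as in step 8 into the one remaining methoxy group gives (3R)-3-[2,2-dimethyl-5-(triisopropylsilyloxy)-2H-chromen-8-yl]-5,7-bis(triisopropylsilyloxy)chroman-4-one F8. A single HF·pyridine treatment then frees all three phenols to give 16.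

3. Step 6. Oxidative addition to the electron-rich, ortho-oxygenated bromide and coupling with the hindered 2,6-disubstituted aryl ketone enolate may be sluggish, and prolonged heating with base may strip silyl groups. The fallback forms the C4–C4a bond last instead; it sets out from 11 (and 2) and returns at 12. Negishi coupling of 11 with the Reformatsky reagent BrZnCH2CO2Et (Pd2(dba)3, XPhos, THF, 60 °C) gives ethyl 2-[2,2-dimethyl-5-(triisopropylsilyloxy)-2H-chromen-8-yl]acetate F9. MeNH(OMe)·HCl and i-PrMgCl (THF, −20 °C) convert it into 2-[2,2-dimethyl-5-(triisopropylsilyloxy)-2H-chromen-8-yl]-N-methoxy-N-methylacetamide F10. Addition of the aryllithium 4 (generated from 2 as in step 2) at −78 °C then gives 12.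

**Further compounds**

F1 | step 8 | 2-[2,2-dimethyl-5-(triisopropylsilyloxy)-2H-chromen-8-yl]-1-[2-hydroxy-6-methoxy-4-(triisopropylsilyloxy)phenyl]ethanone | COc1cc(O[Si](C(C)C)(C(C)C)C(C)C)cc(O)c1C(=O)Cc1ccc(O[Si](C(C)C)(C(C)C)C(C)C)c2C=CC(C)(C)Oc12
F2 | step 8 | racemic 3-[2,2-dimethyl-5-(triisopropylsilyloxy)-2H-chromen-8-yl]-5-methoxy-7-(triisopropylsilyloxy)chroman-4-one | CC1(C)C=Cc2c(O[Si](C(C)C)(C(C)C)C(C)C)ccc(C3COc4cc(O[Si](C(C)C)(C(C)C)C(C)C)cc(OC)c4C3=O)c2O1
F3 | step 8 | (3R,4R)-cis-3-[2,2-dimethyl-5-(triisopropylsilyloxy)-2H-chromen-8-yl]-5-methoxy-7-(triisopropylsilyloxy)chroman-4-ol | CC1(C)C=Cc2c(O[Si](C(C)C)(C(C)C)C(C)C)ccc([C@@H]3COc4cc(O[Si](C(C)C)(C(C)C)C(C)C)cc(OC)c4[C@@H]3O)c2O1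
F4 | step 9 | 1-[2-hydroxy-6-methoxy-4-(triisopropylsilyloxy)phenyl]ethanone | CC(=O)c1c(O)cc(O[Si](C(C)C)(C(C)C)C(C)C)cc1OC
F5 | step 9 | 1-[2-methoxy-4,6-bis(triisopropylsilyloxy)phenyl]ethanone | CC(=O)c1c(OC)cc(O[Si](C(C)C)(C(C)C)C(C)C)cc1O[Si](C(C)C)(C(C)C)C(C)C
F6 | step 9 | 2-[2,2-dimethyl-5-(triisopropylsilyloxy)-2H-chromen-8-yl]-1-[2-methoxy-4,6-bis(triisopropylsilyloxy)phenyl]ethanone | COc1cc(O[Si](C(C)C)(C(C)C)C(C)C)cc(O[Si](C(C)C)(C(C)C)C(C)C)c1C(=O)Cc1ccc(O[Si](C(C)C)(C(C)C)C(C)C)c2C=CC(C)(C)Oc12
F7 | step 9 | 2-diazo-2-[2,2-dimethyl-5-(triisopropylsilyloxy)-2H-chromen-8-yl]-1-[2-methoxy-4,6-bis(triisopropylsilyloxy)phenyl]ethanone | COc1cc(O[Si](C(C)C)(C(C)C)C(C)C)cc(O[Si](C(C)C)(C(C)C)C(C)C)c1C(=O)C(=[N+]=[N-])c1ccc(O[Si](C(C)C)(C(C)C)C(C)C)c2C=CC(C)(C)Oc12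
F8 | step 9 | (3R)-3-[2,2-dimethyl-5-(triisopropylsilyloxy)-2H-chromen-8-yl]-5,7-bis(triisopropylsilyloxy)chroman-4-one | CC1(C)C=Cc2c(O[Si](C(C)C)(C(C)C)C(C)C)ccc([C@@H]3COc4cc(O[Si](C(C)C)(C(C)C)C(C)C)cc(O[Si](C(C)C)(C(C)C)C(C)C)c4C3=O)c2O1
F9 | step 6 | ethyl 2-[2,2-dimethyl-5-(triisopropylsilyloxy)-2H-chromen-8-yl]acetate | CCOC(=O)Cc1ccc(O[Si](C(C)C)(C(C)C)C(C)C)c2C=CC(C)(C)Oc12
F10 | step 6 | 2-[2,2-dimethyl-5-(triisopropylsilyloxy)-2H-chromen-8-yl]-N-methoxy-N-methylacetamide | CON(C)C(=O)Cc1ccc(O[Si](C(C)C)(C(C)C)C(C)C)c2C=CC(C)(C)Oc12
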